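## The problem

The target 17 is an unsymmetrical dibenzoylmethane. A three-carbon 1,3-dicarbonyl chain joins ring A (chain at C1, OMe at C2, prenyl at C3, free OH at C4) to ring B (chain at C1', prenyl at C3', OH at C4'). No ring has to be closed and there is no stereocenter, so the problem is one of regiochemistry and functional-group tolerance. Ring A is the hard part: it is a 1,2,3,4-tetrasubstituted arene in which one oxygen is methylated, the other is free, and the prenyl group sits between them. Electrophilic substitution on a resorcinol does not give this cleanly, because C3 competes with C5 and O-alkylation with C-alkylation. The two ortho-prenylphenols cyclize to 2,2-dimethylchromans in strong acid and do not survive hydrogenation or electrophilic halogen, and the β-diketone is open to retro-Claisen cleavage in strong base and to C-alkylation. Both prenyl groups must therefore be in place before the chain is completed, and the last steps must be mild. The 1,3-diketone can be hidden as a 1,3-diarylpropynone, since hydration of that ynone gives the diketone; a two-carbon alkyne is thus the natural link between ring A and the ring B carbonyl. The enabling feature is that the C4 hydroxyl is para to C1, with OMe at C2 and prenyl at C3. This is the pattern left when a carbon nucleophile adds to the carbonyl next to the methoxy-bearing carbon of 2-methoxy-3-prenyl-1,4-benzoquinone 5 and the ring is reduced back to an arene.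

## Retrosynthesis

**17 to 15.** The C=O bond on the ring A side of 17 is taken back to an alkyne, giving ynone 15 (through pyrrolidine enaminone 16 in the forward sense). Cutting the central CH2–CO bond instead (Claisen logic) would demand a ring A acetophenone whose oxygen pattern must be made by selective chemistry on a resorcinol. The ynone turns both chain carbons next to ring A into sp carbons that an acetylide can deliver. The forward reaction is a formal hydration; only the β-carbon of the ynone is electrophilic, so the diketone is the only outcome.

**15 to 14.** No skeletal bond is cut; the ketone is masked as a dioxolane and the ring B phenol as a MOM ether. The ynone carbonyl cannot coexist with an acetylide or with zinc, so it must be masked during the key step. Both acetals are chosen to fall in one dilute-acid operation. The ring A phenol needs no protection because the key step delivers it free.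

**14 to 5 and 11 (key disconnection).** The bond between ring A C1 and the alkyne carbon is cut. The alternative reading of the same bond, a Sonogashira coupling (PdCl2(PPh3)2, CuI) of a 4-halo-3-methoxy-2-prenylphenol, needs a halide that cannot be made by halogenating a prenylated phenol. A Friedel–Crafts acylation of a 2-prenylresorcinol monoether would face regiochemistry and strong Lewis acid. In quinone 5 the oxidation state of the ring does the differentiation: the C1 carbonyl accepts the nucleophile, the C4 carbonyl becomes the phenol, and the C2 methoxy stays an ether. The forward step asks for 1,2-addition of lithium acetylide 12 at C1 only, then reductive aromatization of quinol 13 without loss of the acetals. Both partners are simple, stable, separately made compounds.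

**5 to 4 to 1 and 2.** The two quinone C=O bonds go back to the para pair of methyl ethers in 4 (oxidative demethylation). The aryl–CH2 bond of 4 is cut to aryllithium 3 and prenyl bromide 2. Lithiation of 1 occurs between the C2 and C4 methoxy groups, which places the prenyl group exactly where ring A needs it, with no isomer problem.

**11 to 10 to 9 to 8 to 7 to 6 and 2.** The dioxolane of 11 comes from ynone 10, the ynone from propargylic alcohol 9, and the carbinol C–C bond from aldehyde 8 and an ethynyl Grignard reagent. MOM ether 8 comes from phenol 7, whose aryl–prenyl bond is cut to 4-hydroxybenzaldehyde 6 and 2. Ring B has two equivalent ortho positions, so a direct C-prenylation is acceptable here even though its chemoselectivity is modest.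

## Roads not taken

**Alternative 1:** Both aryl–prenyl bonds are cut at once, with the diketone hidden in a flavone. Heating the bis(1,1-dimethylallyl) ether A1 would give the 8,3'-diprenylflavone A2 by two aromatic Claisen rearrangements. The merit is real: both prenyl groups arrive late, in one thermal step, from O-ethers, and the unselective C-alkylation of step 3 in the chosen route is avoided. On this count the alternative is better. The weak points lie after the key step. The ring A ether can rearrange to C6 as well as C8. More seriously, A2 carries the ring A C2 oxygen as the pyranone oxygen. To reach 17 the pyranone must be opened by base to the 2-hydroxy diketone A3, a compound that recloses readily and that fragments by retro-Claisen cleavage under the conditions that open it. The chelated, doubly flanked C2 hydroxyl of A3 must then be methylated in the presence of two more reactive phenols and an acidic CH2. That costs several protecting-group operations of doubtful selectivity. The chosen plan pays with one modest prenylation but never has to differentiate the ring A oxygens.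

**Alternative 2:** Ring A is built de novo by cutting C1–C2 and C5–C6. The ketene acetal diene A4 would add to the terminal alkyne of diynone A5, and loss of one acetal methoxy group with desilylation would give ynone A6. This forms two C–C bonds and the ring in one step, fixes the 1,2,3,4 pattern by the regiochemistry of a polarized Diels–Alder reaction, and gives an ynone directly with the ring A phenol free and no ketal to remove. In bond-forming economy it is ahead of the chosen key step, and it needs the same hydration endgame. Its weakness is the partners. A4 is a tetrasubstituted, hydrolytically fragile ketene acetal that must be made from a prenylated β-keto ortho-ester equivalent, and its 1,1-disubstituted terminus slows cycloaddition. A5 is a cross-conjugated diynone with two activated alkynes, prone to double addition and to oligomerization. The chosen plan forms only one bond in its key step, but from a bench-stable quinone and a simple terminal alkyne, each made by a few standard operations.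

**Alternative 3:** The ring B aryl–CO bond and the CO–CH2 bond are cut together. Aryl iodide A7, carbon monoxide A9 and the enolate of acetophenone A8 would combine on a catalyst such as Pd(dba)2 with a wide-bite-angle bisphosphine to give the bis-MOM diketone A10 directly at the right oxidation level. This is the shortest and most convergent route, with no hydration step and only a final MOM removal; in step count it beats the chosen plan. Its weak points are the more acidic product, which consumes base and can react further, the competition from non-carbonylative α-arylation, and the handling of gaseous A9. Above all, A8 must be made from a resorcinol-type ketone by C3-prenylation (C5 and oxygen compete) and by selective protection and methylation of its two phenols. The chosen plan sets against the shorter sequence a ring A whose prenyl position is fixed by directed metalation and whose oxygens are differentiated by the quinone itself.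

Key step: step 8

Remark: 17 is drawn as the diketo tautomer; it is expected to exist largely as its chelated enol forms, which are the same compound for this plan.

## Route

Step 1
Reactants: 1 1,2,4-trimethoxybenzene; 2 1-bromo-3-methylbut-2-ene (prenyl bromide)
Product: 4 1,2,4-trimethoxy-3-(3-methylbut-2-enyl)benzene, via (2,3,6-trimethoxyphenyl)lithium 3 (not isolated)
Conditions: n-BuLi, TMEDA, THF, 0 °C → rt; then 2, −78 °C → rt
Reagents that add atoms: none
Why: Directed ortho-metalation; the C3–H between two methoxy groups is the most acidic and both oxygens hold the lithium, and the aryllithium is alkylated by the primary allylic bromide in an SN2 reaction.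

Step 2
Reactants: 4 1,2,4-trimethoxy-3-(3-methylbut-2-enyl)benzene
Product: 5 2-methoxy-3-(3-methylbut-2-enyl)cyclohexa-2,5-diene-1,4-dione
Conditions: (NH4)2Ce(NO3)6, MeCN/H2O, 0 °C
Reagents that add atoms: water, O
Why: Oxidative demethylation of a para-dimethoxyarene to the 1,4-quinone; the para pair of ethers is oxidized in preference to the ortho pair, the C2 methoxy is retained, and the isolated trisubstituted alkene is much harder to oxidize than the trialkoxyarene.

Step 3
Reactants: 6 4-hydroxybenzaldehyde; 2 1-bromo-3-methylbut-2-ene
Product: 7 4-hydroxy-3-(3-methylbut-2-enyl)benzaldehyde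
Conditions: 10% aq. KOH, 0 °C → rt; then dilute HCl
Reagents that add atoms: none
Why: Ortho C-alkylation of an ambident phenoxide in water, where hydrogen bonding at oxygen diverts part of the alkylation to carbon; the two ortho positions are equivalent, and the O-prenyl ether and unreacted 6 are removed by chromatography.

Step 4
Reactants: 7 4-hydroxy-3-(3-methylbut-2-enyl)benzaldehyde
Product: 8 4-(methoxymethoxy)-3-(3-methylbut-2-enyl)benzaldehyde
Conditions: MOMCl, i-Pr2NEt, CH2Cl2, 0 °C → rt
Reagents that add atoms: chloromethyl methyl ether, COCCl
Why: O-alkylation of the phenol to a MOM acetal, which tolerates organometallic reagents, MnO2 and zinc/acetic acid and is removed by dilute acid.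

Step 5
Reactants: 8 4-(methoxymethoxy)-3-(3-methylbut-2-enyl)benzaldehyde
Product: 9 1-[4-(methoxymethoxy)-3-(3-methylbut-2-enyl)phenyl]prop-2-yn-1-ol (racemic)
Conditions: HC≡CMgBr, THF, 0 °C; then sat. aq. NH4Cl
Reagents that add atoms: ethynylmagnesium bromide, C#C[Mg]Br
Why: 1,2-Addition of an alkynyl Grignard reagent to an aromatic aldehyde; the new stereocenter is formed racemic and is removed in step 6.

Step 6
Reactants: 9 1-[4-(methoxymethoxy)-3-(3-methylbut-2-enyl)phenyl]prop-2-yn-1-ol
Product: 10 1-[4-(methoxymethoxy)-3-(3-methylbut-2-enyl)phenyl]prop-2-yn-1-one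
Conditions: MnO2 (activated, excess), CH2Cl2, rt
Reagents that add atoms: none
Why: MnO2 oxidation of a benzylic, propargylic alcohol to the ynone; the neutral heterogeneous oxidant leaves the prenyl alkene and the MOM ether alone.

Step 7
Reactants: 10 1-[4-(methoxymethoxy)-3-(3-methylbut-2-enyl)phenyl]prop-2-yn-1-one
Product: 11 2-ethynyl-2-[4-(methoxymethoxy)-3-(3-methylbut-2-enyl)phenyl]-1,3-dioxolane
Conditions: (Me3SiOCH2)2, Me3SiOTf (cat.), CH2Cl2, −78 → −20 °C; then pyridine, aq. NaHCO3
Reagents that add atoms: 1,2-bis(trimethylsilyloxy)ethane, C[Si](C)(C)OCCO[Si](C)(C)C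
Why: Noyori ketalization, driven by formation of hexamethyldisiloxane; the aprotic conditions keep free diol away from the electrophilic β-carbon of the ynone, and the low temperature and catalytic silyl triflate should spare the MOM ether and the prenyl alkene.

Step 8
Reactants: 11 2-ethynyl-2-[4-(methoxymethoxy)-3-(3-methylbut-2-enyl)phenyl]-1,3-dioxolane; 5 2-methoxy-3-(3-methylbut-2-enyl)cyclohexa-2,5-diene-1,4-dione
Product: 14 3-methoxy-4-({2-[4-(methoxymethoxy)-3-(3-methylbut-2-enyl)phenyl]-1,3-dioxolan-2-yl}ethynyl)-2-(3-methylbut-2-enyl)phenol, via lithium acetylide 12 (not isolated), via alkynyl quinol 13 (not isolated)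
Conditions: n-BuLi, THF, −78 °C; added to 5 in THF, −78 °C; then AcOH, Zn dust, −78 °C → rt
Reagents that add atoms: none
Why: n-BuLi deprotonates the terminal alkyne of 11, and acetylide 12, a propargylic acetal anion of a kind in routine use as an acyl-ethynyl equivalent, adds 1,2 to the C1 carbonyl of 5; acetic acid protonates the resulting alkoxide to the 4-alkynyl-4-hydroxycyclohexadienone 13. The closest known reactions are the 1,2-addition of lithium acetylides to alkoxy-1,4-benzoquinones at the carbonyl that is not a vinylogous ester, and the zinc/acetic acid reductive aromatization of para-quinols; running them in one flask on this quinone is a matter of operation, not a new reaction type. Site selectivity is the one selectivity required: the C4 carbonyl is deactivated by conjugation with the C2 methoxy group through C3 and is flanked by the prenyl group, whereas C1 is the more electrophilic carbonyl and its neighbouring methoxy oxygen can hold the lithium cation; the hard acetylide at −78 °C should avoid conjugate addition at C5 or C6. Zinc then transfers two electrons to the cross-conjugated dienone and the resulting dienolate expels the tertiary hydroxyl as water in a vinylogous β-elimination, so ring A aromatizes with the former C4 carbonyl as the free phenol and the C2 methoxy untouched. No ring is closed, and the stereocenter of 13 is destroyed on aromatization, so nothing stereochemical has to be controlled. The MOM ether, the dioxolane and both trisubstituted alkenes are not reducible by zinc, and brief exposure to acetic acid in THF at or below room temperature should leave the acetals intact.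

Step 9
Reactants: 14 3-methoxy-4-({2-[4-(methoxymethoxy)-3-(3-methylbut-2-enyl)phenyl]-1,3-dioxolan-2-yl}ethynyl)-2-(3-methylbut-2-enyl)phenol
Product: 15 3-[4-hydroxy-2-methoxy-3-(3-methylbut-2-enyl)phenyl]-1-[4-hydroxy-3-(3-methylbut-2-enyl)phenyl]prop-2-yn-1-one
Conditions: 2 M aq. HCl, MeOH/THF, 45 °C
Reagents that add atoms: water, O
Why: Acid hydrolysis of the ketal (its ionization helped by the para-oxygenated aryl group) and of the MOM acetal; dilute HCl in aqueous methanol at moderate temperature is the standard way to unmask MOM ethers beside prenyl groups without chroman formation, and any β-chloro or β-methoxy enone formed by conjugate addition to the ynone would be converted to the same enaminone in step 10.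

Step 10
Reactants: 15 3-[4-hydroxy-2-methoxy-3-(3-methylbut-2-enyl)phenyl]-1-[4-hydroxy-3-(3-methylbut-2-enyl)phenyl]prop-2-yn-1-one
Product: 17 1-[4-hydroxy-2-methoxy-3-(3-methylbut-2-enyl)phenyl]-3-[4-hydroxy-3-(3-methylbut-2-enyl)phenyl]propane-1,3-dione, via pyrrolidine enaminone 16 (not isolated)
Conditions: pyrrolidine (excess), EtOH, rt → 50 °C; concentrate; then 1 M aq. HCl, THF, rt
Reagents that add atoms: water, O
Why: Aza-Michael addition of a secondary amine to the β-carbon of the ynone gives the vinylogous amide 16 (expected E, geometry without consequence), and aqueous acid hydrolyses it through the iminium ion to the 1,3-diketone; the conditions are mild enough for the prenyl groups and the free phenols.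

## Compound list

1 | 1,2,4-trimethoxybenzene | COc1ccc(OC)c(OC)c1 | starting material
2 | 1-bromo-3-methylbut-2-ene (prenyl bromide) | CC(C)=CCBr | starting material
3 | (2,3,6-trimethoxyphenyl)lithium | COc1ccc(OC)c([Li])c1OC | intermediate (not isolated)
4 | 1,2,4-trimethoxy-3-(3-methylbut-2-enyl)benzene | COc1ccc(OC)c(CC=C(C)C)c1OC | intermediate
5 | 2-methoxy-3-(3-methylbut-2-enyl)cyclohexa-2,5-diene-1,4-dione | COC1=C(CC=C(C)C)C(=O)C=CC1=O | intermediate
6 | 4-hydroxybenzaldehyde | O=Cc1ccc(O)cc1 | starting material
7 | 4-hydroxy-3-(3-methylbut-2-enyl)benzaldehyde | CC(C)=CCc1cc(C=O)ccc1O | intermediate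
8 | 4-(methoxymethoxy)-3-(3-methylbut-2-enyl)benzaldehyde | COCOc1ccc(C=O)cc1CC=C(C)C | intermediate
9 | 1-[4-(methoxymethoxy)-3-(3-methylbut-2-enyl)phenyl]prop-2-yn-1-ol (racemic) | C#CC(O)c1ccc(OCOC)c(CC=C(C)C)c1 | intermediate
10 | 1-[4-(methoxymethoxy)-3-(3-methylbut-2-enyl)phenyl]prop-2-yn-1-one | C#CC(=O)c1ccc(OCOC)c(CC=C(C)C)c1 | intermediate
11 | 2-ethynyl-2-[4-(methoxymethoxy)-3-(3-methylbut-2-enyl)phenyl]-1,3-dioxolane | C#CC1(c2ccc(OCOC)c(CC=C(C)C)c2)OCCO1 | intermediate
12 | ({2-[4-(methoxymethoxy)-3-(3-methylbut-2-enyl)phenyl]-1,3-dioxolan-2-yl}ethynyl)lithium | [Li]C#CC1(c2ccc(OCOC)c(CC=C(C)C)c2)OCCO1 | intermediate (not isolated)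
13 | 4-hydroxy-3-methoxy-4-({2-[4-(methoxymethoxy)-3-(3-methylbut-2-enyl)phenyl]-1,3-dioxolan-2-yl}ethynyl)-2-(3-methylbut-2-enyl)cyclohexa-2,5-dien-1-one (racemic) | COC1=C(CC=C(C)C)C(=O)C=CC1(O)C#CC3(c2ccc(OCOC)c(CC=C(C)C)c2)OCCO3 | intermediate (not isolated)
14 | 3-methoxy-4-({2-[4-(methoxymethoxy)-3-(3-methylbut-2-enyl)phenyl]-1,3-dioxolan-2-yl}ethynyl)-2-(3-methylbut-2-enyl)phenol | COc1c(C#CC2(c3ccc(OCOC)c(CC=C(C)C)c3)OCCO2)ccc(O)c1CC=C(C)C | intermediate
15 | 3-[4-hydroxy-2-methoxy-3-(3-methylbut-2-enyl)phenyl]-1-[4-hydroxy-3-(3-methylbut-2-enyl)phenyl]prop-2-yn-1-one | COc1c(C#CC(=O)c2ccc(O)c(CC=C(C)C)c2)ccc(O)c1CC=C(C)C | intermediate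
16 | (E)-3-[4-hydroxy-2-methoxy-3-(3-methylbut-2-enyl)phenyl]-1-[4-hydroxy-3-(3-methylbut-2-enyl)phenyl]-3-(pyrrolidin-1-yl)prop-2-en-1-one | COc1c(/C(=C\C(=O)c2ccc(O)c(CC=C(C)C)c2)N3CCCC3)ccc(O)c1CC=C(C)C | intermediate (not isolated)
17 | 1-[4-hydroxy-2-methoxy-3-(3-methylbut-2-enyl)phenyl]-3-[4-hydroxy-3-(3-methylbut-2-enyl)phenyl]propane-1,3-dione | COc1c(C(=O)CC(=O)c2ccc(O)c(CC=C(C)C)c2)ccc(O)c1CC=C(C)C | target

## Step count and least certain steps

Total: 10 steps. Longest linear sequence: 8 steps (steps 3 to 10, from 6); the quinone branch (steps 1 and 2) joins at step 8.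

**Step 8 (key step).** The most likely failure is loss of the dioxolane during the acidic zinc stage. Its ionization is assisted by the para-alkoxyaryl group and by zinc diacetate acting as a Lewis acid, and the ynone so released would itself be reduced by zinc. A second risk is electron transfer from the acetylide to the quinone in place of addition. The fallback sets out from 9 and 5 and comes back at 15; it carries the future carbonyl through the key step one oxidation level lower, where nothing can ionize. Alcohol 9 would be silylated (TBSCl, imidazole) to the tert-butyldimethylsilyl ether F1. Its lithium acetylide would be added to 5 to give the silyloxy quinol F2, which zinc/acetic acid would reduce to the silyloxy alkynylphenol F3. Bu4NF would release the propargylic diol F4, MnO2 would oxidize it to the MOM-protected ynone F5, and the conditions of step 9 would remove the MOM group to give 15.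

**Step 7.** The carbonyl of 10 is deactivated by the para-alkoxyaryl group, so ketalization may be slow. The unhindered, strongly electrophilic terminal ynone could then be consumed by conjugate addition or oligomerization first, and raising the amount of silyl triflate or the temperature invites loss of the aryl MOM ether. The fallback sets out from 8 and comes back at 11; it changes the sequence so that the alkyne terminus is capped with silicon while the ketone is made and masked. Lithium (trimethylsilyl)acetylide would add to 8 to give the silyl-capped propargylic alcohol F6, and MnO2 would give the silyl-capped ynone F7. Its shielded β-carbon allows longer ketalization times, leading to the silyl-capped dioxolane F8, and K2CO3 in methanol would remove the silyl group to give 11.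

**Step 10.** Pyrrolidine is basic enough to deprotonate both phenols. The ring B phenoxide para to the carbonyl and the ring A phenoxide para to the alkyne both push electron density into the ynone, so conjugate addition may stall or need forcing. The fallback sets out from 15 and comes back at 17; it uses a weakly basic α-nucleophile and a heterocycle as the masked diketone. Hydroxylamine hydrochloride with NaOAc in ethanol would give the 3,5-diarylisoxazole F9 (either regioisomer serves). Mo(CO)6 in wet acetonitrile would cleave the N–O bond to the primary enaminone F10, and dilute aqueous HCl would hydrolyse it to 17.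

**Step 3.** Chemoselectivity between O- and C-alkylation is poor, and dialkylation and low conversion are expected, so the material throughput of the ring B branch may be inadequate. The fallback sets out from 6 and comes back at 7; it delivers the prenyl group through oxygen by a sigmatropic shift. Phenol 6 would be O-alkylated with methyl 2-methylbut-3-en-2-yl carbonate and Pd(PPh3)4 to the 1,1-dimethylallyl ether F11. Heating in N,N-diethylaniline would effect the aromatic Claisen rearrangement to 7, with the allyl unit inverted to the linear prenyl group at the only available ortho position.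

## Further compounds

F1 | step 8 | tert-butyl(dimethyl)({1-[4-(methoxymethoxy)-3-(3-methylbut-2-enyl)phenyl]prop-2-yn-1-yl}oxy)silane (racemic) | C#CC(O[Si](C)(C)C(C)(C)C)c1ccc(OCOC)c(CC=C(C)C)c1
F2 | step 8 | 4-(3-{[tert-butyl(dimethyl)silyl]oxy}-3-[4-(methoxymethoxy)-3-(3-methylbut-2-enyl)phenyl]prop-1-yn-1-yl)-4-hydroxy-3-methoxy-2-(3-methylbut-2-enyl)cyclohexa-2,5-dien-1-one (mixture of diastereomers) | COC1=C(CC=C(C)C)C(=O)C=CC1(O)C#CC(O[Si](C)(C)C(C)(C)C)c2ccc(OCOC)c(CC=C(C)C)c2
F3 | step 8 | 4-(3-{[tert-butyl(dimethyl)silyl]oxy}-3-[4-(methoxymethoxy)-3-(3-methylbut-2-enyl)phenyl]prop-1-yn-1-yl)-3-methoxy-2-(3-methylbut-2-enyl)phenol (racemic) | COc1c(C#CC(O[Si](C)(C)C(C)(C)C)c2ccc(OCOC)c(CC=C(C)C)c2)ccc(O)c1CC=C(C)C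
F4 | step 8 | 4-{3-hydroxy-3-[4-(methoxymethoxy)-3-(3-methylbut-2-enyl)phenyl]prop-1-yn-1-yl}-3-methoxy-2-(3-methylbut-2-enyl)phenol (racemic) | COc1c(C#CC(O)c2ccc(OCOC)c(CC=C(C)C)c2)ccc(O)c1CC=C(C)C
F5 | step 8 | 3-[4-hydroxy-2-methoxy-3-(3-methylbut-2-enyl)phenyl]-1-[4-(methoxymethoxy)-3-(3-methylbut-2-enyl)phenyl]prop-2-yn-1-one | COc1c(C#CC(=O)c2ccc(OCOC)c(CC=C(C)C)c2)ccc(O)c1CC=C(C)C
F6 | step 7 | 1-[4-(methoxymethoxy)-3-(3-methylbut-2-enyl)phenyl]-3-(trimethylsilyl)prop-2-yn-1-ol (racemic) | C[Si](C)(C)C#CC(O)c1ccc(OCOC)c(CC=C(C)C)c1
F7 | step 7 | 1-[4-(methoxymethoxy)-3-(3-methylbut-2-enyl)phenyl]-3-(trimethylsilyl)prop-2-yn-1-one | C[Si](C)(C)C#CC(=O)c1ccc(OCOC)c(CC=C(C)C)c1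
F8 | step 7 | ({2-[4-(methoxymethoxy)-3-(3-methylbut-2-enyl)phenyl]-1,3-dioxolan-2-yl}ethynyl)(trimethyl)silane | C[Si](C)(C)C#CC1(c2ccc(OCOC)c(CC=C(C)C)c2)OCCO1
F9 | step 10 | 4-{5-[4-hydroxy-3-(3-methylbut-2-enyl)phenyl]-1,2-oxazol-3-yl}-3-methoxy-2-(3-methylbut-2-enyl)phenol | COc1c(-c2cc(-c3ccc(O)c(CC=C(C)C)c3)on2)ccc(O)c1CC=C(C)C
F10 | step 10 | (Z)-3-amino-3-[4-hydroxy-2-methoxy-3-(3-methylbut-2-enyl)phenyl]-1-[4-hydroxy-3-(3-methylbut-2-enyl)phenyl]prop-2-en-1-one | COc1c(/C(N)=C/C(=O)c2ccc(O)c(CC=C(C)C)c2)ccc(O)c1CC=C(C)C
F11 | step 3 | 4-[(2-methylbut-3-en-2-yl)oxy]benzaldehyde | C=CC(C)(C)Oc1ccc(C=O)cc1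
A1 | alternative 1 | 7-[(2-methylbut-3-en-2-yl)oxy]-2-{4-[(2-methylbut-3-en-2-yl)oxy]phenyl}chromen-4-one | C=CC(C)(C)Oc1ccc(-c2cc(=O)c3ccc(OC(C)(C)C=C)cc3o2)cc1
A2 | alternative 1 | 7-hydroxy-2-[4-hydroxy-3-(3-methylbut-2-enyl)phenyl]-8-(3-methylbut-2-enyl)chromen-4-one | CC(C)=CCc1cc(-c2cc(=O)c3ccc(O)c(CC=C(C)C)c3o2)ccc1O
A3 | alternative 1 | 1-[2,4-dihydroxy-3-(3-methylbut-2-enyl)phenyl]-3-[4-hydroxy-3-(3-methylbut-2-enyl)phenyl]propane-1,3-dione | CC(C)=CCc1c(O)ccc(C(=O)CC(=O)c2ccc(O)c(CC=C(C)C)c2)c1O
A4 | alternative 2 | 1,1-dimethoxy-2-(3-methylbut-2-enyl)-3-(trimethylsilyloxy)buta-1,3-diene | COC(OC)=C(CC=C(C)C)C(=C)O[Si](C)(C)C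
A5 | alternative 2 | 1-[4-(methoxymethoxy)-3-(3-methylbut-2-enyl)phenyl]penta-1,4-diyn-3-one | C#CC(=O)C#Cc1ccc(OCOC)c(CC=C(C)C)c1
A6 | alternative 2 | 1-[4-hydroxy-2-methoxy-3-(3-methylbut-2-enyl)phenyl]-3-[4-(methoxymethoxy)-3-(3-methylbut-2-enyl)phenyl]prop-2-yn-1-one | COc1c(C(=O)C#Cc2ccc(OCOC)c(CC=C(C)C)c2)ccc(O)c1CC=C(C)C
A7 | alternative 3 | 4-iodo-1-(methoxymethoxy)-2-(3-methylbut-2-enyl)benzene | COCOc1ccc(I)cc1CC=C(C)C
A8 | alternative 3 | 1-[2-methoxy-4-(methoxymethoxy)-3-(3-methylbut-2-enyl)phenyl]ethanone | COCOc1ccc(C(C)=O)c(OC)c1CC=C(C)C
A9 | alternative 3 | carbon monoxide | [C-]#[O+]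
A10 | alternative 3 | 1-[2-methoxy-4-(methoxymethoxy)-3-(3-methylbut-2-enyl)phenyl]-3-[4-(methoxymethoxy)-3-(3-methylbut-2-enyl)phenyl]propane-1,3-dione | COCOc1ccc(C(=O)CC(=O)c2ccc(OCOC)c(CC=C(C)C)c2)c(OC)c1CC=C(C)C
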